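**Plan**

- The retrosynthesis first removes the three O-methyl groups and then returns ring C to the cyclohexenone oxidation level. Ring C carries OH at C1, the aryl ether oxygen at C2 and the ethano bridge at C4 (para to OH), which is the pattern of a 2-aryloxy-4-alkylcyclohex-2-en-1-one.
- That enone is cut at C2–C3 (aldol) and C4–C5 (conjugate addition) into an aryloxymethyl vinyl ketone carrying rings A and B and 4-(2,3-dimethoxyphenyl)butanal carrying ring D.
- The vinyl ketone is cut at the acyl–vinyl bond (Weinreb amide), the ArO–CH2 bond (Williamson) and the A–B bridge (Wittig). The butanal is cut at the styrenyl bond of its side chain (Wittig).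
- Forward: rings A, B and D are bought as benzenes. The A–B bibenzyl phenol is made, etherified and vinylated, and the ring D butanal is made separately. Ring C is then built by annulation, aromatised, and the methyl ethers are cleaved.
- Stereochemistry: the target is achiral. The one stereocentre of the route (C4 of the cyclohexenone) forms racemic and is erased on aromatisation, and alkene geometries are erased by hydrogenation.

Key step: step 8

Remark on the chemistry: compounds 1, 2, 5, 8, 9 and 13 are taken as purchasable, and alkenes 3 and 10 are carried on as geometric mixtures because the next step saturates them.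

**Route**

Step 1
Reactants: 1 (3-methoxybenzyl)triphenylphosphonium chloride; 2 4-(benzyloxy)benzaldehyde
Product: 3 1-(benzyloxy)-4-[2-(3-methoxyphenyl)ethenyl]benzene (E/Z mixture)
Conditions: KOtBu, THF, 0 °C to rt
Reagents that add atoms: none
Why: Wittig olefination of a semi-stabilised benzylic ylide with an aromatic aldehyde is dependable, and the geometric mixture is of no consequence because the alkene is saturated next.

Step 2
Reactants: 3 1-(benzyloxy)-4-[2-(3-methoxyphenyl)ethenyl]benzene
Product: 4 4-[2-(3-methoxyphenyl)ethyl]phenol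
Conditions: H2 (1 atm), 10% Pd/C, EtOAc/EtOH, rt
Reagents that add atoms: none
Why: Heterogeneous catalytic hydrogenation should saturate the stilbene and hydrogenolyse the benzyl ether in one operation while the aryl methyl ether stays intact.

Step 3
Reactants: 4 4-[2-(3-methoxyphenyl)ethyl]phenol; 5 2-chloro-N-methoxy-N-methylacetamide
Product: 6 N-methoxy-2-{4-[2-(3-methoxyphenyl)ethyl]phenoxy}-N-methylacetamide
Conditions: K2CO3, KI (cat.), DMF, 60 °C
Reagents that add atoms: none
Why: Williamson ether synthesis by SN2 attack of the phenoxide on the activated α-chloro amide places the future ring C ether oxygen and delivers the Weinreb amide directly.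

Step 4
Reactants: 6 N-methoxy-2-{4-[2-(3-methoxyphenyl)ethyl]phenoxy}-N-methylacetamide
Product: 7 1-{4-[2-(3-methoxyphenyl)ethyl]phenoxy}but-3-en-2-one
Conditions: CH2=CHMgBr, THF, −78 to 0 °C; inverse quench into cold 1 M HCl; crude enone kept cold with BHT and used at once
Reagents that add atoms: vinylmagnesium bromide, C=C[Mg]Br
Why: Weinreb ketone synthesis, in which the chelated tetrahedral adduct prevents a second addition and the acidic inverse quench keeps the released amine protonated so that it cannot add to the enone.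

Step 5
Reactants: 8 2,3-dimethoxybenzaldehyde; 9 [2-(1,3-dioxolan-2-yl)ethyl]triphenylphosphonium bromide
Product: 10 2-[3-(2,3-dimethoxyphenyl)prop-2-en-1-yl]-1,3-dioxolane (mainly Z, E/Z mixture)
Conditions: KOtBu, THF, 0 °C to rt
Reagents that add atoms: none
Why: Wittig olefination with a non-stabilised ylide attaches the three-carbon masked aldehyde, and the alkene geometry is irrelevant because it is hydrogenated next.

Step 6
Reactants: 10 2-[3-(2,3-dimethoxyphenyl)prop-2-en-1-yl]-1,3-dioxolane
Product: 11 2-[3-(2,3-dimethoxyphenyl)propyl]-1,3-dioxolane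
Conditions: H2 (1 atm), 10% Pd/C, EtOAc, rt
Reagents that add atoms: none
Why: Catalytic hydrogenation of the styrenyl double bond under neutral conditions leaves the acetal and the aryl methyl ethers untouched.

Step 7
Reactants: 11 2-[3-(2,3-dimethoxyphenyl)propyl]-1,3-dioxolane
Product: 12 4-(2,3-dimethoxyphenyl)butanal
Conditions: 1 M HCl, THF/H2O, rt
Reagents that add atoms: water, O
Why: Acid-catalysed acetal hydrolysis frees the aldehyde, and nothing else in the molecule is labile to dilute acid.

Step 8
Reactants: 12 4-(2,3-dimethoxyphenyl)butanal; 13 pyrrolidine; 7 1-{4-[2-(3-methoxyphenyl)ethyl]phenoxy}but-3-en-2-one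
Product: 16 rac-4-[2-(2,3-dimethoxyphenyl)ethyl]-2-{4-[2-(3-methoxyphenyl)ethyl]phenoxy}cyclohex-2-en-1-one, via pyrrolidine enamine 14 (not isolated), via 1,5-ketoaldehyde 15 (not isolated)
Conditions: 12 + 13, 4 Å MS, PhMe, 0 °C to rt; then 7 (slight deficiency), 0 °C to rt; then AcOH/NaOAc/H2O, 80 °C
Reagents that add atoms: water, O (supplies the aldehyde oxygen of 15 only; it is lost again on dehydration to 16)
Why: Aldehyde 12 and pyrrolidine 13 condense to enamine 14, whose β-carbon adds to the vinyl terminus of 7; the acetate buffer then hydrolyses the adduct to ketoaldehyde 15, in which the enol of the aryloxymethyl ketone attacks the aldehyde and the aldol loses water to the conjugated enone. The closest known reaction is the Stork enamine Robinson annulation of aldehydes with methyl or ethyl vinyl ketone to 4-substituted cyclohex-2-enones. Ring C closes by a 6-(enolendo)-exo-trig aldol, the enol C=C lying inside the new ring and the aldehyde C=O outside it. The only new stereocentre, C4, forms racemic without control, and none is needed because step 9 makes this carbon aromatic. The step needs regioselective closure and a single conjugate addition: only the OAr-bearing α-carbon can reach the aldehyde through a six-membered transition state (the other α-carbon would close a cyclobutane) and its protons are inductively acidified, while preforming 14 before 7 is added and the greater hindrance of the adduct enamine should hold the addition at one equivalent of enone.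

Step 9
Reactants: 16 rac-4-[2-(2,3-dimethoxyphenyl)ethyl]-2-{4-[2-(3-methoxyphenyl)ethyl]phenoxy}cyclohex-2-en-1-one
Product: 17 4-[2-(2,3-dimethoxyphenyl)ethyl]-2-{4-[2-(3-methoxyphenyl)ethyl]phenoxy}phenol
Conditions: Pd(OCOCF3)2 (5 mol %), 2-(dimethylamino)pyridine (10 mol %), TsOH·H2O (20 mol %), O2 (1 atm), DMSO, 80 °C
Reagents that add atoms: none
Why: Palladium-catalysed aerobic dehydrogenation of a cyclohexenone, in which a divalent palladium enolate at C6 undergoes β-hydride elimination to the cross-conjugated dienone that tautomerises to the phenol while O2 returns zerovalent palladium to the divalent state, so the racemic centre disappears.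

Step 10
Reactants: 17 4-[2-(2,3-dimethoxyphenyl)ethyl]-2-{4-[2-(3-methoxyphenyl)ethyl]phenoxy}phenol
Product: 18 3-[2-(4-hydroxy-3-{4-[2-(3-hydroxyphenyl)ethyl]phenoxy}phenyl)ethyl]benzene-1,2-diol (target)
Conditions: BBr3 (excess), CH2Cl2, −78 °C to rt; then H2O, 0 °C
Reagents that add atoms: none
Why: BBr3 demethylation cleaves the three aryl methyl ethers by bromide attack at the methyl carbon of the boron-complexed ether, whereas the diaryl ether offers no sp3 carbon and should survive.

**Compound list**

1 | (3-methoxybenzyl)triphenylphosphonium chloride | COc1cccc(C[P+](c2ccccc2)(c2ccccc2)c2ccccc2)c1.[Cl-] | starting material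
2 | 4-(benzyloxy)benzaldehyde | O=Cc1ccc(OCc2ccccc2)cc1 | starting material
3 | 1-(benzyloxy)-4-[2-(3-methoxyphenyl)ethenyl]benzene (E/Z mixture) | COc1cccc(C=Cc2ccc(OCc3ccccc3)cc2)c1 | intermediate
4 | 4-[2-(3-methoxyphenyl)ethyl]phenol | COc1cccc(CCc2ccc(O)cc2)c1 | intermediate
5 | 2-chloro-N-methoxy-N-methylacetamide | CON(C)C(=O)CCl | starting material
6 | N-methoxy-2-{4-[2-(3-methoxyphenyl)ethyl]phenoxy}-N-methylacetamide | CON(C)C(=O)COc1ccc(CCc2cccc(OC)c2)cc1 | intermediate
7 | 1-{4-[2-(3-methoxyphenyl)ethyl]phenoxy}but-3-en-2-one | C=CC(=O)COc1ccc(CCc2cccc(OC)c2)cc1 | intermediate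
8 | 2,3-dimethoxybenzaldehyde | COc1cccc(C=O)c1OC | starting material
9 | [2-(1,3-dioxolan-2-yl)ethyl]triphenylphosphonium bromide | C1COC(CC[P+](c2ccccc2)(c2ccccc2)c2ccccc2)O1.[Br-] | starting material
10 | 2-[3-(2,3-dimethoxyphenyl)prop-2-en-1-yl]-1,3-dioxolane (mainly Z, E/Z mixture) | COc1cccc(C=CCC2OCCO2)c1OC | intermediate
11 | 2-[3-(2,3-dimethoxyphenyl)propyl]-1,3-dioxolane | COc1cccc(CCCC2OCCO2)c1OC | intermediate
12 | 4-(2,3-dimethoxyphenyl)butanal | COc1cccc(CCCC=O)c1OC | intermediate
13 | pyrrolidine | C1CCNC1 | starting material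
14 | 1-[(E)-4-(2,3-dimethoxyphenyl)but-1-en-1-yl]pyrrolidine (not isolated) | COc1cccc(CC/C=C/N2CCCC2)c1OC | intermediate
15 | rac-2-[2-(2,3-dimethoxyphenyl)ethyl]-6-{4-[2-(3-methoxyphenyl)ethyl]phenoxy}-5-oxohexanal (not isolated) | O=CC(CCc1cccc(OC)c1OC)CCC(=O)COc1ccc(CCc2cccc(OC)c2)cc1 | intermediate
16 | rac-4-[2-(2,3-dimethoxyphenyl)ethyl]-2-{4-[2-(3-methoxyphenyl)ethyl]phenoxy}cyclohex-2-en-1-one | O=C1CCC(CCc2cccc(OC)c2OC)C=C1Oc1ccc(CCc2cccc(OC)c2)cc1 | intermediate
17 | 4-[2-(2,3-dimethoxyphenyl)ethyl]-2-{4-[2-(3-methoxyphenyl)ethyl]phenoxy}phenol | COc1cccc(CCc2ccc(Oc3cc(CCc4cccc(OC)c4OC)ccc3O)cc2)c1 | intermediate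
18 | 3-[2-(4-hydroxy-3-{4-[2-(3-hydroxyphenyl)ethyl]phenoxy}phenyl)ethyl]benzene-1,2-diol | Oc1cccc(CCc2ccc(Oc3cc(CCc4cccc(O)c4O)ccc3O)cc2)c1 | target

**Step count and risks**

Total steps: 10. Longest linear sequence: 7 steps (steps 1, 2, 3, 4, 8, 9, 10); the ring D branch (steps 5–7) joins at step 8.

Steps most likely to fail:

1. Step 8. The aryloxymethyl vinyl ketone may polymerise or add twice faster than the single conjugate addition proceeds, or the aldol closure may stop before dehydration. In that case ring C would be annulated with plain methyl vinyl ketone and the ether oxygen introduced afterwards. Setting out from 12 (as its enamine 14), addition to methyl vinyl ketone and acetate-buffer cyclisation would pass through 2-[2-(2,3-dimethoxyphenyl)ethyl]-5-oxohexanal F1, which is not isolated, to 4-[2-(2,3-dimethoxyphenyl)ethyl]cyclohex-2-en-1-one F2. Nucleophilic epoxidation (H2O2, NaOH, MeOH, 0 °C) would give 5-[2-(2,3-dimethoxyphenyl)ethyl]-7-oxabicyclo[4.1.0]heptan-2-one F3. Heating F3 with phenol 4 and Cs2CO3 in DMF should open the epoxide at the carbon next to the carbonyl and, after loss of water, return to the route at 16.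

2. Step 9. The aerobic dehydrogenation may stall through aggregation of the palladium catalyst, or oxidation at the benzylic carbons may compete. The second ring unsaturation would then be introduced by selenoxide elimination. From 16, kinetic deprotonation at C6 (LiN(iPr)2, THF, −78 °C) and trapping with PhSeBr would give 4-[2-(2,3-dimethoxyphenyl)ethyl]-2-{4-[2-(3-methoxyphenyl)ethyl]phenoxy}-6-(phenylselanyl)cyclohex-2-en-1-one F4. Oxidation (H2O2, pyridine, CH2Cl2, 0 °C) would form the selenoxide 6-(benzeneseleninyl)-4-[2-(2,3-dimethoxyphenyl)ethyl]-2-{4-[2-(3-methoxyphenyl)ethyl]phenoxy}cyclohex-2-en-1-one F5. Its syn-elimination would give 4-[2-(2,3-dimethoxyphenyl)ethyl]-2-{4-[2-(3-methoxyphenyl)ethyl]phenoxy}cyclohexa-2,5-dien-1-one F6, the keto tautomer of the phenol, which should enolise on work-up and rejoin the route at 17.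

3. Step 4. The N,O-dimethylhydroxylamine released on quench may add to the new enone, and the enone may oligomerise on concentration. The four-carbon unit would then be attached at the alcohol oxidation level with no amine present. From phenol 4, base-mediated opening of 2-vinyloxirane at its terminal carbon (K2CO3, DMF, 80 °C) would give 1-{4-[2-(3-methoxyphenyl)ethyl]phenoxy}but-3-en-2-ol F7. Oxidation of this allylic alcohol with MnO2 (CH2Cl2, rt) would return to the route at 7, taken on as a filtered solution.

**Further compounds**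

F1 | step 8 | rac-2-[2-(2,3-dimethoxyphenyl)ethyl]-5-oxohexanal (not isolated) | CC(=O)CCC(C=O)CCc1cccc(OC)c1OC
F2 | step 8 | rac-4-[2-(2,3-dimethoxyphenyl)ethyl]cyclohex-2-en-1-one | O=C1CCC(CCc2cccc(OC)c2OC)C=C1
F3 | step 8 | 5-[2-(2,3-dimethoxyphenyl)ethyl]-7-oxabicyclo[4.1.0]heptan-2-one (racemic, diastereomer mixture) | O=C1CCC(CCc2cccc(OC)c2OC)C2OC12
F4 | step 9 | 4-[2-(2,3-dimethoxyphenyl)ethyl]-2-{4-[2-(3-methoxyphenyl)ethyl]phenoxy}-6-(phenylselanyl)cyclohex-2-en-1-one (racemic, diastereomer mixture) | O=C1C([Se]c2ccccc2)CC(CCc3cccc(OC)c3OC)C=C1Oc1ccc(CCc2cccc(OC)c2)cc1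
F5 | step 9 | 6-(benzeneseleninyl)-4-[2-(2,3-dimethoxyphenyl)ethyl]-2-{4-[2-(3-methoxyphenyl)ethyl]phenoxy}cyclohex-2-en-1-one (racemic, diastereomer mixture, not isolated) | O=C1C([Se](=O)c2ccccc2)CC(CCc3cccc(OC)c3OC)C=C1Oc1ccc(CCc2cccc(OC)c2)cc1
F6 | step 9 | rac-4-[2-(2,3-dimethoxyphenyl)ethyl]-2-{4-[2-(3-methoxyphenyl)ethyl]phenoxy}cyclohexa-2,5-dien-1-one (not isolated) | O=C1C=CC(CCc2cccc(OC)c2OC)C=C1Oc1ccc(CCc2cccc(OC)c2)cc1
F7 | step 4 | rac-1-{4-[2-(3-methoxyphenyl)ethyl]phenoxy}but-3-en-2-ol | C=CC(O)COc1ccc(CCc2cccc(OC)c2)cc1
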